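I started from a one-step world: with growth alone, each living end takes up free monomer at 8.00 s⁻¹, and nothing ends a chain.

    free monomer + initiator → living end + monomer in chains (k1 = 2.5 M⁻¹ s⁻¹)
    free monomer + living end → monomer in chains + living end, rate k2*[living end]*[free monomer] (k2 = 800 M⁻¹ s⁻¹)
    living end → dead end A (k3 = 0.23 s⁻¹)
    pre-initiator → initiator (k4 = 0.034 s⁻¹)
    initiator + impurity → spent initiator B (k5 = 9.5 × 10⁶ M⁻¹ s⁻¹)

free monomer 10 mM; pre-initiator 20 µM; impurity 2.9 µM; time 5.0 min

- average number of monomer units in a chain (chains begun, living or dead) at 5.0 min
- part of the free monomer that has reacted at 5.0 min

- the average divides the monomer in chains by the number of chains begun, living and dead together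
- run time (flask): 5.0 min

Next I added the step to dead end A. A living end lasts 4.35 s on average, shorter than the run, so I expected chains to finish inside the run. In that lifetime a chain adds 34.8 units to the one it received on starting. With [free monomer] held at its charge, this flask gets 35.8 units per chain, the kinetic chain length: one unit from initiation plus growth rate over death rate.

Then I added the rest. At the charges, impurity takes initiator at 27.5 s⁻¹ against 0.0250 s⁻¹ for free monomer, each a pseudo-first-order rate, so I let the impurity spend its own charge of initiator first. That leaves 17.1 µM to begin chains. The half-lives of pre-initiator, 0.34 min, and of initiator against free monomer at its charge, 0.46 min, are shorter than the run, so I counted that amount as begun. My reckoning for this flask was therefore a chain length of 35.8 and 6.12 % of the free monomer reacted.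

The forecast gave 34.7 and 5.9 %, and its grounds opened: “The impurity destroys the first 2.9 µM of initiator within about 5 s”. Both my numbers stood above the forecast's.

The simulation of this flask gave 34.7 and 5.92 %, so the forecast was right within the tolerance. At 50.0 min the part reacted in this flask read 5.94 %, with 94.1 % of the free monomer still there and living end at 0 mM. Raising the free monomer to 11.0 mM, the other charges and the time held, moved the computed chain length by 3.47, and the kinetic chain length rises by 3.58 over that step.

For the neighbour flask with 2.5 mM of free monomer, the kinetic chain length gives 9.70 units. The simulation of that flask gave 9.41.

The constants come from no measurement; the result is computed.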